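Two questions stand here: how the starting rate follows c(substrate) round Wednesday's charge, and how much target Friday's flask holds at its end.

| flask | substrate | partner | time |
|---|---|---|---|
| Wednesday's | 250 mM | 300 mM |  |
| Thursday's | 750 mM | 300 mM |  |
| Friday's | 150 mM | 200 mM | 16 min |

| Wednesday's run: time / min | Wednesday's run: [target] / mM | Thursday's run: time / min | Thursday's run: [target] / mM |
|---|---|---|---|
| 0.64 | 3.5 | 0.64 | 10.3 |
| 1.4 | 7.4 | 1.4 | 28.8 |
| 3.2 | 25.6 | 3.2 | 72.9 |
| 7.2 | 50.8 | 7.2 | 173.6 |
| 16 | 108.8 | 16 | 293.0 |

(each reading ± 2 mM)

- apparent order in [substrate] of the starting rate, round the charge of the Wednesday's run (the rate where two percent of its substrate have turned into target) (one fixed amount of target, the same in the runs compared)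
- target in the Friday's run at 16 min, as a share of the substrate charged

- Overall: substrate + partner -> target.
- Constant volume, constant temperature.
- What is held in complexes is read along with the free species.
- "The second partner" is partner.
- An order is taken over about fifteen percent of the charge, up and down.

We carry one quantity, the substrate lifetime: the elapsed time divided by the natural logarithm of the substrate charged over the substrate left, each target counting as one substrate gone. Wednesday's last reading gives 28.0 min.

Take the main step first, substrate plus partner to target, with a rate proportional to c(substrate) times c(partner). At fixed c(partner), a lifetime then does not depend on the substrate charged, and it goes inversely with c(partner). At 3.2 min, Wednesday gives 29.6 min and Thursday, from 750 mM instead of 250 mM, gives 31.3 min. These lie as close as a scatter of 2 mM allows, so we reckon an order near one. Scaled to Friday's partner charge, the early lifetime becomes 44.4 min, which puts 30.2% of Friday's substrate through by 16 min.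

Now add what happens along the way. Wednesday's partner falls as it is used, yet the whole-run lifetime is shorter than the early one, so we take it that target speeds the step. Scaling the whole-run lifetime instead gives 42.0 min and lifts our number to 31.7%. Last comes the partner itself: both runs charge 300 mM, so our step down to Friday's 200 mM rests on the first order in c(partner) assumed above, and we have not held that order against the fall of partner within the runs.

The forecast gives an order of 1, from 0.8 to 1.25, and 25.5%, from 21% to 30%, holding that “depletion offsets acceleration”. Our reckoning for Friday stands higher than the forecast.

The order comes out at 1.0, and Friday's flask gives 32.7%, 7.2 percentage points above the forecast.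

    substrate + partner ⇌ intermediate, settled at all times (1.370 /M)
    substrate + partner → target (0.8340 /M/min)
    2 partner ⇌ idle reagent dimer, settled at all times (113.0 /M)
    substrate + partner + target → 2 target (7.200 /M²/min)

Friday's share is a lifetime of 40.4 min. The main reason it is this long is the tying up of partner as idle reagent dimer: the same Friday flask without that dimer reaches 86.7%, a lifetime of 7.93 min. On Thursday's flask, Wednesday's lifetime puts a quarter of the charge at 8.06 min, and it stood there at 7.92 min.

The runs come from a simulation on assumed constants; noise was put on by code.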